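A first exchange with an equilibrium constant of 0.14 cannot empty blue of starting complex against the leaving ligand it sets free.

    complex with three exchanged + incoming ligand ⇌ leaving ligand + complex with four exchanged (K1 = 1.1, k1 = 41 L mol⁻¹ h⁻¹)
    starting complex + incoming ligand ⇌ leaving ligand + complex with one exchanged (K2 = 0.14, k2 = 14 L mol⁻¹ h⁻¹)
    complex with one exchanged + incoming ligand ⇌ leaving ligand + complex with two exchanged (K3 = 0.50, k3 = 4.5 L mol⁻¹ h⁻¹)
    scavenger + leaving ligand → scavenged by-product (k4 = 1500 L mol⁻¹ h⁻¹)
    complex with two exchanged + incoming ligand ⇌ leaving ligand + complex with three exchanged (K5 = 0.28, k5 = 32 L mol⁻¹ h⁻¹)
    leaving ligand + starting complex ⇌ idle adduct, settled at all times (K6 = 190 L mol⁻¹)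

- blue: starting complex 20 mM; incoming ligand 30.0 mM; scavenger 20.0 mM; time 20 h
- violet: starting complex 20 mM; incoming ligand 30.0 mM; scavenger 30.0 mM; time 20 h

1. part of the starting complex that has reacted at the end, blue
2. part of the starting complex that has reacted at the end, violet
3. what raising the concentration of scavenger from its lowest to its highest value here does to the part of the starting complex that has reacted (changes below 5 percentage points count as none) (it rises / no change / it falls)

- amounts and yields of leaving ligand count idle adduct too
- what has gone from starting complex into another species counts as reacted, even if it can come back
- run time (blue): 20 h

**Ledger first.** Each exchange uses one incoming ligand and frees one leaving ligand. By step 4 alone, free leaving ligand has a half-life of 1.4 min, shorter than the 1.7 h of starting complex by the forward first exchange. Blue is therefore reckoned to use its 20.0 mM of scavenger, which leaves 10.0 mM of incoming ligand to share with the leaving ligand freed afterwards. That 1.7 h is short against 20 h, but it belongs to one forward step as charged, so balance along the whole chain is an assumption of this reckoning: the exchanges are frozen there. Each complex then stands to the one before it as that step's constant times one ratio.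

**First trial.** Try a ratio of 2.00. Summed over the chain, the complexes come to 2.06 per starting complex, so c(starting complex) is 9.70 mM. The margin of 10.0 mM must cover incoming ligand, free leaving ligand and idle adduct, which gives c(leaving ligand) of 2.06 mM. Counting the adduct lowers c(starting complex) to 8.15 mM, so 59.3% has reacted.

**Weak link.** The trial ratio is the weak link. At 2.00 the chain holds 21.9 mM of exchanges, less than the 25.9 mM the ledger demands. At 2.25 the sum is 2.45, c(leaving ligand) is 2.08 mM and c(starting complex) is 7.04 mM. The chain now holds 27.5 mM, more than the ledger's 25.3 mM. Interpolating between the two gaps, 2.16 is the ladder ratio, free incoming ligand over free leaving ligand at balance. That commits blue to 62.8% reacted. Violet has 30.0 mM of scavenger, more than blue, and its margin is 0 mM, so the ledger sets its exchanges at 30.0 mM, or 1.50 per complex. Blue's ladder ratio gives a sum of 2.30 and 1.49 exchanges per complex, close to that. The frozen chain therefore reckons violet at 56.5% reacted, lower than blue.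

**Forecast, result.** The forecast, higher for both flasks than this reckoning, gives 72% and 85%, with it rises against the fall reckoned here, as “the free leaving ligand then pushes the strongly reversible first step back”. The simulation gives 63.2% for blue and 80.1% for violet: it rises, by 17 percentage points, mainly because of the difference in scavenger. Violet stands above its balance figure, and after 200 h it has come down to 74.5%.

**Back step.** In blue, the ladder ratio puts 0.303 complex with one exchanged beside each starting complex, and the table holds 0.302 after 200 h. The fall back of the first exchange is part of what stops blue: without it, blue reaches 92.3%. The neighbour of violet with 120 mM of incoming ligand ends with 0% of its scavenger and a ratio of 4.37. Its first step therefore calls for 0.611, and that neighbour holds 0.606.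

The numbers of this flask are made up; no experiment stands behind them.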